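A direct plan would acylate the auxiliary (4S)-4-isopropyl-1,3-oxazolidin-2-one A2 with 3-(3,4,5-trimethoxyphenyl)propanoic acid A1 to the imide A3, dimerise the lithium enolate of A3 with PhI(OAc)2 to the (2R,3R)-bis-imide A4, cleave both para-methyl ethers with BCl3 to the bis-phenol A5 and reduce off the auxiliaries with LiAlH4. Its weakest steps would be:
- the oxidative enolate homocoupling, which would make the central bond and both stereocentres in one bimolecular step and leave meso and (S,S) isomers to be removed;
- the cleavage of two of six aryl methyl ethers with BCl3 on the most advanced intermediate, where over- or under-cleavage would cost precious material;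
- the loading and removal of two auxiliaries, two steps that add no bond of the target.

**Plan of the new route**
The C2–C3 bond is not made; it is bought in diethyl succinate.
The retrosynthesis cuts the C2–H and C3–H bonds (with the two benzylic C–H bonds) back to the flat, achiral (2E,3E)-bis(arylidene)succinic acid 4, then the two C=C bonds of 4 by a twofold Stobbe condensation.
Enabling feature: the target is C2-symmetric, and C2 and C3 are C–H carbons lying between an ArCH2 group and a CH2OH (a reduced carboxyl), so in 4 each olefin sits 1,3 to the distal carboxylate as in an itaconic acid.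
No ring is formed at any stage; both arenes are bought.
Hence no C–C coupling sets a stereocentre, no auxiliary is carried, and the para-phenols travel as benzyl ethers, so no methyl ether is cleaved.

Key step: step 2

Assumption: the (S,S)-enantiomer of Et-DuPHOS is taken to give the (R)-configured 2-(arylmethyl)succinic unit, by analogy with β-aryl itaconates; if a trial on the mono-arylidene half-ester shows the opposite sense, the (R,R)-ligand is used and nothing else changes.

Step 1
Reactants: 1 4-(benzyloxy)-3,5-dimethoxybenzaldehyde (two molecules); 2 diethyl succinate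
Product: 4 (2E,3E)-2,3-bis[4-(benzyloxy)-3,5-dimethoxybenzylidene]butanedioic acid, via mono-arylidene half-ester sodium salt 3 (not isolated)
Conditions: NaOEt (5 equiv), EtOH, reflux, 1 (2.2 equiv), N2, light excluded; then H2O, reflux; aq. HCl to pH 2; recrystallisation
Reagents that add atoms: none
Why: This is a twofold Stobbe condensation, in which the succinate enolate adds to 1, the aldolate lactonises onto the γ-ester and E1cB opening gives the (E)-half-ester salt 3, whose CH2 (α to the carboxylate and γ to the enoate) repeats the sequence with the second aldehyde through a lactone onto the remaining ester, so that each aldehyde oxygen ends in a carboxylate, each aryl group ends trans to the carboxyl on its own olefinic carbon and every carbon of the target is assembled without a stereocentre.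

Step 2
Reactants: 4 (2E,3E)-2,3-bis[4-(benzyloxy)-3,5-dimethoxybenzylidene]butanedioic acid
Product: 6 (2R,3R)-2,3-bis[4-(benzyloxy)-3,5-dimethoxybenzyl]butanedioic acid, via (2R)-monoene diacid 5 (not isolated)
Conditions: [Rh(cod)((S,S)-Et-DuPHOS)]BF4 (2 mol %), Et3N (0.2 equiv), H2 (10 bar), degassed MeOH, 30 °C, light excluded; aq. HCl; crystallisation to remove the meso diacid
Reagents that add atoms: none
Why: Proposed new method: each C=C of 4 stands 1,3 to the distal carboxylate exactly as in a β-aryl itaconic acid, so the cationic monovalent-rhodium bisphosphine should bind olefin and carboxylate as a chelate, add H2 oxidatively, deliver hydride to the benzylic carbon to give a five-membered trivalent-rhodium alkyl carboxylate chelate and close the cycle by C–H reductive elimination at C2 (then at C3); the closest known reaction type is the hydrogenation of 2-arylidenesuccinic acids and their half-esters (Stobbe itaconates) with [Rh(cod)(Et-DuPHOS)]BF4 or Ru(OAc)2(BINAP), here run twice on one molecule. No ring is closed. Both stereocentres are C–H centres set by the catalyst: the C2-symmetric ligand selects the same olefin face in each half, first on the diene and then on monoene 5, which is itself an ordinary 3-substituted 2-arylidenesuccinic acid, so the first centre should only perturb a catalyst-controlled event. Because two independent selections are made, a wrong-face event should end mainly in the separable meso diacid and not in the (2S,3S) enantiomer, so the enantiomeric purity of the C2-symmetric fraction should exceed the single-event selectivity, and minor E/Z isomers of 4 should converge as they do for β-substituted itaconates. The step needs 1,2- and not 1,4-addition of H2 and no olefin migration: the (E,E) geometry puts both aryl groups on the inner positions of the diene, which twists the two acrylic units out of plane and denies the planar s-cis diene binding that 1,4-addition requires, while carboxylate chelation holds the metal on one olefin at a time; benzyl ethers and arenes are inert to the homogeneous catalyst.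

Step 3
Reactants: 6 (2R,3R)-2,3-bis[4-(benzyloxy)-3,5-dimethoxybenzyl]butanedioic acid
Product: 7 (2R,3R)-2,3-bis[4-(benzyloxy)-3,5-dimethoxybenzyl]butane-1,4-diol
Conditions: BH3·SMe2 (5 equiv), THF, 0 °C → rt; careful H2O quench at 0 °C; aq. work-up, EtOAc extraction
Reagents that add atoms: none
Why: This is a chemoselective borane reduction of carboxylic acids, which runs through acyloxyboranes without any base, so the α-stereocentres cannot epimerise (CH2OH keeps the CIP rank of CO2H, hence still 2R,3R) and the benzyl and methyl aryl ethers are untouched.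

Step 4
Reactants: 7 (2R,3R)-2,3-bis[4-(benzyloxy)-3,5-dimethoxybenzyl]butane-1,4-diol
Product: 8 (2R,3R)-2,3-bis(4-hydroxy-3,5-dimethoxybenzyl)butane-1,4-diol (5,5'-dimethoxysecoisolariciresinol)
Conditions: H2 (1 atm), 10% Pd/C, EtOAc–MeOH, rt
Reagents that add atoms: none
Why: This is a catalytic hydrogenolysis of benzyl aryl ethers, which should free both para-phenols under neutral conditions while the aryl methyl ethers, the primary alcohols and the two stereocentres (attached to the arenes only through C–C bonds) stay as they are.

## Compound list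
1 | 4-(benzyloxy)-3,5-dimethoxybenzaldehyde | COc1cc(C=O)cc(OC)c1OCc1ccccc1 | starting material
2 | diethyl succinate | CCOC(=O)CCC(=O)OCC | starting material
3 | sodium (3E)-4-[4-(benzyloxy)-3,5-dimethoxyphenyl]-3-(ethoxycarbonyl)but-3-enoate | CCOC(=O)/C(CC(=O)[O-])=C/c1cc(OC)c(OCc2ccccc2)c(OC)c1.[Na+] | intermediate
4 | (2E,3E)-2,3-bis[4-(benzyloxy)-3,5-dimethoxybenzylidene]butanedioic acid | OC(=O)/C(=C/c1cc(OC)c(OCc2ccccc2)c(OC)c1)/C(=C\c1cc(OC)c(OCc2ccccc2)c(OC)c1)C(=O)O | intermediate
5 | (2R,3E)-2-[4-(benzyloxy)-3,5-dimethoxybenzyl]-3-[4-(benzyloxy)-3,5-dimethoxybenzylidene]butanedioic acid | COc1cc(C[C@@H](C(=O)O)/C(=C\c2cc(OC)c(OCc3ccccc3)c(OC)c2)C(=O)O)cc(OC)c1OCc1ccccc1 | intermediate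
6 | (2R,3R)-2,3-bis[4-(benzyloxy)-3,5-dimethoxybenzyl]butanedioic acid | COc1cc(C[C@@H](C(=O)O)[C@H](C(=O)O)Cc2cc(OC)c(OCc3ccccc3)c(OC)c2)cc(OC)c1OCc1ccccc1 | intermediate
7 | (2R,3R)-2,3-bis[4-(benzyloxy)-3,5-dimethoxybenzyl]butane-1,4-diol | COc1cc(C[C@@H](CO)[C@H](CO)Cc2cc(OC)c(OCc3ccccc3)c(OC)c2)cc(OC)c1OCc1ccccc1 | intermediate
8 | (2R,3R)-2,3-bis(4-hydroxy-3,5-dimethoxybenzyl)butane-1,4-diol | COc1cc(C[C@@H](CO)[C@H](CO)Cc2cc(OC)c(O)c(OC)c2)cc(OC)c1O | target

Total step count: 4. Longest linear sequence: 4 steps (1 + 2 → 4 → 6 → 7 → 8).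

## Steps most likely to fail

**Step 2 (Proposed new method).** The second hydrogen delivery may follow the first stereocentre instead of the catalyst and raise the share of meso diacid. The olefin of 5 may migrate to the tetrasubstituted position, which erases the first centre. Hydride may also go to C2 instead of the benzylic carbon through the competing α-carboxylate chelate, which would lower face control. The fallback uses known chemistry, sets out from 1 and 2 and comes back at 7. The Stobbe condensation would be stopped after one aldehyde (KOtBu, tBuOH, 1 equiv of 1) to give (3E)-4-[4-(benzyloxy)-3,5-dimethoxyphenyl]-3-(ethoxycarbonyl)but-3-enoic acid F1. Its single olefin is a standard substrate for [Rh(cod)((S,S)-Et-DuPHOS)]BF4/H2 in MeOH and should give (3R)-4-[4-(benzyloxy)-3,5-dimethoxyphenyl]-3-(ethoxycarbonyl)butanoic acid F2. Reduction of the ester in the presence of the carboxylate (Ca(BH4)2, EtOH, on the potassium salt), then acid, would close (4R)-4-[4-(benzyloxy)-3,5-dimethoxybenzyl]dihydrofuran-2(3H)-one F3. Separately, 1 would be reduced (NaBH4, MeOH) to [4-(benzyloxy)-3,5-dimethoxyphenyl]methanol F4 and brominated (PBr3, Et2O) to 2-(benzyloxy)-5-(bromomethyl)-1,3-dimethoxybenzene F5. Enolisation of F3 (LiN(SiMe3)2, THF, −78 °C) and alkylation with F5 anti to the C4 substituent would give (3R,4R)-3,4-bis[4-(benzyloxy)-3,5-dimethoxybenzyl]dihydrofuran-2(3H)-one F6, which LiAlH4 would open to 7. The second centre would then come from substrate-controlled alkylation of a ring instead of a second hydrogenation.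

**Step 1.** The second condensation may stall at the carboxylate stage, because deprotonation next to a carboxylate and E1cB opening of the second lactone are slow, while Cannizzaro and Claisen side reactions consume aldehyde. The fallback sets out from 1 and 2 and comes back at 4. The condensation would be run stepwise, first to (3E)-4-[4-(benzyloxy)-3,5-dimethoxyphenyl]-3-(ethoxycarbonyl)but-3-enoic acid F1, the compound that also opens the fallback to step 2. Re-esterification (EtOH, H2SO4) would give diethyl (2E)-2-[4-(benzyloxy)-3,5-dimethoxybenzylidene]butanedioate F7, so that the second Stobbe condensation with 1 (NaOEt, EtOH) runs on a diester. This would give (2E,3E)-2,3-bis[4-(benzyloxy)-3,5-dimethoxybenzylidene]butanedioic acid monoethyl ester F8, and saponification (aq. NaOH, then HCl) would give 4.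

**Step 3.** The reduction may stop at the hydroxy acid, which would lactonise on work-up, if insoluble acyloxyborane aggregates form from the diacid. The fallback sets out from 6 and comes back at 7. The acid would be converted by Fischer esterification (MeOH, H2SO4, no base present) into dimethyl (2R,3R)-2,3-bis[4-(benzyloxy)-3,5-dimethoxybenzyl]butanedioate F9. F9 would be reduced with LiAlH4 (THF, 0 °C) to 7, hydride addition to the esters being faster than enolisation.

## Further compounds
F1 | step 2 | (3E)-4-[4-(benzyloxy)-3,5-dimethoxyphenyl]-3-(ethoxycarbonyl)but-3-enoic acid | CCOC(=O)/C(CC(=O)O)=C/c1cc(OC)c(OCc2ccccc2)c(OC)c1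
F2 | step 2 | (3R)-4-[4-(benzyloxy)-3,5-dimethoxyphenyl]-3-(ethoxycarbonyl)butanoic acid | CCOC(=O)[C@@H](CC(=O)O)Cc1cc(OC)c(OCc2ccccc2)c(OC)c1
F3 | step 2 | (4R)-4-[4-(benzyloxy)-3,5-dimethoxybenzyl]dihydrofuran-2(3H)-one | O=C1C[C@@H](Cc2cc(OC)c(OCc3ccccc3)c(OC)c2)CO1
F4 | step 2 | [4-(benzyloxy)-3,5-dimethoxyphenyl]methanol | COc1cc(CO)cc(OC)c1OCc1ccccc1
F5 | step 2 | 2-(benzyloxy)-5-(bromomethyl)-1,3-dimethoxybenzene | COc1cc(CBr)cc(OC)c1OCc1ccccc1
F6 | step 2 | (3R,4R)-3,4-bis[4-(benzyloxy)-3,5-dimethoxybenzyl]dihydrofuran-2(3H)-one | O=C1OC[C@H](Cc2cc(OC)c(OCc3ccccc3)c(OC)c2)[C@H]1Cc1cc(OC)c(OCc2ccccc2)c(OC)c1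
F7 | step 1 | diethyl (2E)-2-[4-(benzyloxy)-3,5-dimethoxybenzylidene]butanedioate | CCOC(=O)C/C(=C\c1cc(OC)c(OCc2ccccc2)c(OC)c1)C(=O)OCC
F8 | step 1 | (2E,3E)-2,3-bis[4-(benzyloxy)-3,5-dimethoxybenzylidene]butanedioic acid monoethyl ester | CCOC(=O)/C(=C/c1cc(OC)c(OCc2ccccc2)c(OC)c1)/C(=C\c1cc(OC)c(OCc2ccccc2)c(OC)c1)C(=O)O
F9 | step 3 | dimethyl (2R,3R)-2,3-bis[4-(benzyloxy)-3,5-dimethoxybenzyl]butanedioate | COc1cc(C[C@@H](C(=O)OC)[C@H](C(=O)OC)Cc2cc(OC)c(OCc3ccccc3)c(OC)c2)cc(OC)c1OCc1ccccc1
A1 | direct plan | 3-(3,4,5-trimethoxyphenyl)propanoic acid | COc1cc(CCC(=O)O)cc(OC)c1OC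
A2 | direct plan | (4S)-4-isopropyl-1,3-oxazolidin-2-one | CC(C)[C@H]1COC(=O)N1
A3 | direct plan | (4S)-4-isopropyl-3-[3-(3,4,5-trimethoxyphenyl)propanoyl]-1,3-oxazolidin-2-one | COc1cc(CCC(=O)N2[C@@H](C(C)C)COC2=O)cc(OC)c1OC
A4 | direct plan | (4S,4'S)-3,3'-[(2R,3R)-2,3-bis(3,4,5-trimethoxybenzyl)butanedioyl]bis(4-isopropyl-1,3-oxazolidin-2-one) | COc1cc(C[C@@H](C(=O)N2[C@@H](C(C)C)COC2=O)[C@H](C(=O)N2[C@@H](C(C)C)COC2=O)Cc2cc(OC)c(OC)c(OC)c2)cc(OC)c1OC
A5 | direct plan | (4S,4'S)-3,3'-[(2R,3R)-2,3-bis(4-hydroxy-3,5-dimethoxybenzyl)butanedioyl]bis(4-isopropyl-1,3-oxazolidin-2-one) | COc1cc(C[C@@H](C(=O)N2[C@@H](C(C)C)COC2=O)[C@H](C(=O)N2[C@@H](C(C)C)COC2=O)Cc2cc(OC)c(O)c(OC)c2)cc(OC)c1O
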